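**Plan**

Building blocks (flavanone numbering, ring B primed): 2,4-dihydroxyacetophenone 1 supplies ring A with C4 and C3, 4-(benzyloxy)benzyl alcohol 2 supplies ring B with C2, and geraniol 3 supplies the side chain.
Retrosynthetic cuts, in order: the O–Si bond at O7, the geranyl ether bond at O4', the C2–C3 bond of ring C, the C3=N2 bond of a diazoketone, and the O1–C2 ether bond.
Forward: rings A and B are joined through O1–C2 by etherification, C3 is turned into a diazo carbon, ring C is closed by forming C2–C3, and only then is the benzyl group on O4' exchanged for geranyl and O7 unmasked.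
Enabling feature: C3 is an unsubstituted CH2 between the C4 ketone and C2, and C2 is a benzylic ether carbon whose two hydrogens are enantiotopic in the open-chain aryl benzyl ether, so ring C can be closed by inserting a C3 carbenoid into one C2–H bond.
Stereochemistry: the only stereocentre, C2 (S), is created in that insertion under control of a chiral dirhodium tetracarboxylate; every later step is neutral or buffered so that ring C cannot open and racemise.

Key step: step 5

Remark on the chemistry: the enantiomer of Rh2(PTTL)4 that gives the 2S product is used in this insertion.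

**Route**

Step 1
Reactants: 1 2,4-dihydroxyacetophenone
Product: 4 1-[2-hydroxy-4-(triisopropylsilyloxy)phenyl]ethanone
Conditions: TIPSCl (1.05 equiv), imidazole, CH2Cl2, 0 °C to rt
Reagents that add atoms: triisopropylsilyl chloride, CC(C)[Si](Cl)(C(C)C)C(C)C
Why: Regioselective silyl ether formation, since the 2-OH is locked in a hydrogen bond to the acetyl carbonyl and shielded by it, so that only the free and more acidic 4-OH should be silylated.

Step 2
Reactants: 4 1-[2-hydroxy-4-(triisopropylsilyloxy)phenyl]ethanone; 2 4-(benzyloxy)benzyl alcohol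
Product: 5 1-[2-(4-benzyloxybenzyloxy)-4-(triisopropylsilyloxy)phenyl]ethanone
Conditions: PPh3, DIAD, THF, 0 °C to rt
Reagents that add atoms: none
Why: Mitsunobu etherification, in which the ortho-acyl phenol is acidic enough to protonate the betaine and displaces the primary benzylic oxyphosphonium group by SN2 under neutral conditions that should leave the base-sensitive aryl silyl ether para to the ketone intact.

Step 3
Reactants: 5 1-[2-(4-benzyloxybenzyloxy)-4-(triisopropylsilyloxy)phenyl]ethanone
Product: 6 1-[2-(4-benzyloxybenzyloxy)-4-(triisopropylsilyloxy)phenyl]-4,4,4-trifluorobutane-1,3-dione (used crude)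
Conditions: LiN(SiMe3)2 (1.1 equiv), THF, −78 °C; CF3CO2CH2CF3 (1.2 equiv), −78 °C; aq. HCl (1 M) quench
Reagents that add atoms: 2,2,2-trifluoroethyl trifluoroacetate, O=C(OCC(F)(F)F)C(F)(F)F
Why: Crossed Claisen condensation, in which the kinetic lithium enolate of the methyl ketone is acylated by the activated trifluoroethyl ester to give the 1,3-diketone that activates C3 for diazo transfer.

Step 4
Reactants: 6 1-[2-(4-benzyloxybenzyloxy)-4-(triisopropylsilyloxy)phenyl]-4,4,4-trifluorobutane-1,3-dione
Product: 7 1-[2-(4-benzyloxybenzyloxy)-4-(triisopropylsilyloxy)phenyl]-2-diazoethanone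
Conditions: MsN3 (1.5 equiv), Et3N (1.5 equiv), H2O (1 equiv), MeCN, rt
Reagents that add atoms: methanesulfonyl azide, CS(=O)(=O)N=[N+]=[N-]
Why: Detrifluoroacetylative diazo transfer of the Regitz type, in which the enolised diketone takes up the diazo group from the sulfonyl azide and the trifluoroacetyl group leaves as the N-sulfonyl amide, which should give the terminal diazoketone without touching the silyl or benzyl ethers.

Step 5
Reactants: 7 1-[2-(4-benzyloxybenzyloxy)-4-(triisopropylsilyloxy)phenyl]-2-diazoethanone
Product: 8 (2S)-2-[4-(benzyloxy)phenyl]-7-(triisopropylsilyloxy)chroman-4-one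
Conditions: Rh2(PTTL)4 [dirhodium tetrakis(N-phthaloyl-tert-leucinate)] (2 mol %, enantiomer giving (2S)-8), CH2Cl2, 0 °C, 7 added over 4 h by syringe pump (final 0.01 M)
Reagents that add atoms: none
Why: Rh2(PTTL)4, a tetracarboxylate of divalent rhodium, expels N2 from 7 to give an electrophilic carbenoid at C3, which inserts into one benzylic C2–H bond of the ether through a concerted, hydride-transfer-like three-centre transition state, forming C2–C3 and releasing the catalyst. The closest known reaction type is the chiral dirhodium carboxylate-catalysed intramolecular C–H insertion of 2-alkoxyphenyl diazomethyl ketones to 2-substituted chroman-4-ones. Ring C closes as a six-membered ring by 1,6-insertion (C3 onto C2 across C4, C4a, C8a and O1); a five-membered alternative does not exist because the 1,5-position is O1 itself. The C2 stereocentre arises by catalyst control alone, the phthalimido and tert-butyl walls of the carboxylate shell differentiating the two enantiotopic benzylic hydrogens of the achiral substrate. The step needs insertion to outrun oxonium ylide formation at O1 with [1,2]-benzyl shift, attack on ring B and carbene dimerisation; the doubly activated C2–H (next to oxygen and on a para-alkoxyphenyl ring), the weakly nucleophilic O1 (conjugated to the C4 ketone through ring A), a carboxylate rather than a perfluoroacyl catalyst and high dilution should secure this. No alkene is present, which is why O4' carries a benzyl group at this stage and not the geranyl chain.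

Step 6
Reactants: 8 (2S)-2-[4-(benzyloxy)phenyl]-7-(triisopropylsilyloxy)chroman-4-one
Product: 9 (2S)-2-(4-hydroxyphenyl)-7-(triisopropylsilyloxy)chroman-4-one
Conditions: H2 (1 atm), 10% Pd/C, EtOAc, rt, stopped at full conversion
Reagents that add atoms: none
Why: Catalytic hydrogenolysis of a benzyl aryl ether, whose primary O–CH2Ph bond should be cleaved well before the secondary cyclic C2–O1 bond or the aryl ketone is attacked, in a neutral medium that leaves C2 configurationally intact.

Step 7
Reactants: 9 (2S)-2-(4-hydroxyphenyl)-7-(triisopropylsilyloxy)chroman-4-one; 3 geraniol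
Product: 10 (2S)-2-{4-[(2E)-3,7-dimethylocta-2,6-dien-1-yloxy]phenyl}-7-(triisopropylsilyloxy)chroman-4-one
Conditions: PPh3, THF, 0 °C; DIAD added last, dropwise; 0 °C to rt
Reagents that add atoms: none
Why: Mitsunobu etherification with a primary allylic alcohol, in which the 4'-phenol displaces the geranyloxyphosphonium group by SN2 with the E-alkene retained, while late addition of the azodicarboxylate keeps the phenoxide concentration low so that ring C should not open.

Step 8
Reactants: 10 (2S)-2-{4-[(2E)-3,7-dimethylocta-2,6-dien-1-yloxy]phenyl}-7-(triisopropylsilyloxy)chroman-4-one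
Product: 11 (2S)-2-{4-[(2E)-3,7-dimethylocta-2,6-dien-1-yloxy]phenyl}-7-hydroxychroman-4-one (CNP0302343.1)
Conditions: Bu4NF (1.1 equiv), AcOH (1.2 equiv), THF, 0 °C
Reagents that add atoms: none
Why: Fluoride-mediated cleavage of an aryl silyl ether, fast for the O–Si bond para to the ketone, with acetic acid buffering so that the liberated phenoxide is protonated and neither retro-oxa-Michael opening at C2 nor loss of the geranyl ether should occur.

**Compound list**

1 | 2,4-dihydroxyacetophenone | CC(=O)c1ccc(O)cc1O | starting material
2 | 4-(benzyloxy)benzyl alcohol | OCc1ccc(OCc2ccccc2)cc1 | starting material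
3 | geraniol | CC(C)=CCC/C(C)=C/CO | starting material
4 | 1-[2-hydroxy-4-(triisopropylsilyloxy)phenyl]ethanone | CC(=O)c1ccc(O[Si](C(C)C)(C(C)C)C(C)C)cc1O | intermediate
5 | 1-[2-(4-benzyloxybenzyloxy)-4-(triisopropylsilyloxy)phenyl]ethanone | CC(=O)c1ccc(O[Si](C(C)C)(C(C)C)C(C)C)cc1OCc1ccc(OCc2ccccc2)cc1 | intermediate
6 | 1-[2-(4-benzyloxybenzyloxy)-4-(triisopropylsilyloxy)phenyl]-4,4,4-trifluorobutane-1,3-dione | O=C(CC(=O)C(F)(F)F)c1ccc(O[Si](C(C)C)(C(C)C)C(C)C)cc1OCc1ccc(OCc2ccccc2)cc1 | intermediate
7 | 1-[2-(4-benzyloxybenzyloxy)-4-(triisopropylsilyloxy)phenyl]-2-diazoethanone | [N-]=[N+]=CC(=O)c1ccc(O[Si](C(C)C)(C(C)C)C(C)C)cc1OCc1ccc(OCc2ccccc2)cc1 | intermediate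
8 | (2S)-2-[4-(benzyloxy)phenyl]-7-(triisopropylsilyloxy)chroman-4-one | c1ccccc1COc1ccc([C@@H]2CC(=O)c3ccc(O[Si](C(C)C)(C(C)C)C(C)C)cc3O2)cc1 | intermediate
9 | (2S)-2-(4-hydroxyphenyl)-7-(triisopropylsilyloxy)chroman-4-one | Oc1ccc([C@@H]2CC(=O)c3ccc(O[Si](C(C)C)(C(C)C)C(C)C)cc3O2)cc1 | intermediate
10 | (2S)-2-{4-[(2E)-3,7-dimethylocta-2,6-dien-1-yloxy]phenyl}-7-(triisopropylsilyloxy)chroman-4-one | CC(C)=CCC/C(C)=C/COc1ccc([C@@H]2CC(=O)c3ccc(O[Si](C(C)C)(C(C)C)C(C)C)cc3O2)cc1 | intermediate
11 | (2S)-2-{4-[(2E)-3,7-dimethylocta-2,6-dien-1-yloxy]phenyl}-7-hydroxychroman-4-one | CC(C)=CCC/C(C)=C/COc1ccc([C@@H]2CC(=O)c3ccc(O)cc3O2)cc1 | target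

**Step count**

Total: 8 steps. Longest linear sequence: 8 steps (from 1; compounds 2 and 3 are purchased).

**Steps most likely to fail**

Step 5. The carbenoid may be diverted into oxonium ylide formation at O1 followed by [1,2]-benzyl migration, or the catalyst may discriminate poorly between the two enantiotopic hydrogens. The fallback sets out from 4 and returns at 8. Condensation of 4 with N,N-dimethylformamide dimethyl acetal (toluene, 90 °C) should give (E)-3-(dimethylamino)-1-[2-hydroxy-4-(triisopropylsilyloxy)phenyl]prop-2-en-1-one F1. Acid-induced cyclisation with loss of dimethylamine (HCl, CH2Cl2, rt) should then give 7-(triisopropylsilyloxy)chromen-4-one F2. Enantioselective conjugate addition of 4-(benzyloxy)phenylboronic acid under divalent palladium catalysis [Pd(OCOCF3)2, 4-tert-butyl-2-(pyridin-2-yl)oxazoline in the enantiomeric form that delivers the 2S series, NH4PF6, H2O, 1,2-dichloroethane, 60 °C] should give 8. Here ring C is closed at O1–C2 and the stereocentre is set by aryl transfer to C2.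

Step 7. The free 4'-phenoxide can push open ring C through a quinone methide, eroding the C2 configuration, and the activated geranyl unit can suffer allylic transposition. The fallback sets out from 4 and returns at 10; it carries the geranyl ether through the insertion and also makes the hydrogenolysis of step 6 unnecessary. Alkylation of 4-hydroxybenzyl alcohol with geranyl bromide (K2CO3, acetone, rt) should give 4-[(2E)-3,7-dimethylocta-2,6-dien-1-yloxy]benzyl alcohol F3. Mitsunobu coupling with 4 under the conditions of step 2 should give 1-[2-(4-geranyloxybenzyloxy)-4-(triisopropylsilyloxy)phenyl]ethanone F4. Trifluoroacetylation as in step 3 should give 1-[2-(4-geranyloxybenzyloxy)-4-(triisopropylsilyloxy)phenyl]-4,4,4-trifluorobutane-1,3-dione F5. Diazo transfer as in step 4 should give 1-[2-(4-geranyloxybenzyloxy)-4-(triisopropylsilyloxy)phenyl]-2-diazoethanone F6. Insertion with Rh2(PTTL)4 (enantiomer giving the 2S product) in CH2Cl2 at 0 °C, with slow addition to a final 0.005 M so that intermolecular cyclopropanation of the trisubstituted alkenes cannot compete, should give 10.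

Step 2. Coupling may be slow or incomplete because the phenol is chelated to the ketone, and the electron-rich benzylic oxyphosphonium species may ionise and benzylate ring A at carbon. The fallback sets out from 4 and returns at 5: Williamson etherification with 4-(benzyloxy)benzyl chloride, K2CO3 and catalytic NaI in anhydrous acetone at 50 °C, the dry medium protecting the silyl ether (no new compound, F0).

**Further compounds**

F1 | step 5 | (E)-3-(dimethylamino)-1-[2-hydroxy-4-(triisopropylsilyloxy)phenyl]prop-2-en-1-one | CN(C)/C=C/C(=O)c1ccc(O[Si](C(C)C)(C(C)C)C(C)C)cc1O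
F2 | step 5 | 7-(triisopropylsilyloxy)chromen-4-one | O=c1ccoc2cc(O[Si](C(C)C)(C(C)C)C(C)C)ccc12
F3 | step 7 | 4-[(2E)-3,7-dimethylocta-2,6-dien-1-yloxy]benzyl alcohol | CC(C)=CCC/C(C)=C/COc1ccc(CO)cc1
F4 | step 7 | 1-[2-(4-geranyloxybenzyloxy)-4-(triisopropylsilyloxy)phenyl]ethanone | CC(C)=CCC/C(C)=C/COc1ccc(COc2cc(O[Si](C(C)C)(C(C)C)C(C)C)ccc2C(C)=O)cc1
F5 | step 7 | 1-[2-(4-geranyloxybenzyloxy)-4-(triisopropylsilyloxy)phenyl]-4,4,4-trifluorobutane-1,3-dione | CC(C)=CCC/C(C)=C/COc1ccc(COc2cc(O[Si](C(C)C)(C(C)C)C(C)C)ccc2C(=O)CC(=O)C(F)(F)F)cc1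
F6 | step 7 | 1-[2-(4-geranyloxybenzyloxy)-4-(triisopropylsilyloxy)phenyl]-2-diazoethanone | CC(C)=CCC/C(C)=C/COc1ccc(COc2cc(O[Si](C(C)C)(C(C)C)C(C)C)ccc2C(=O)C=[N+]=[N-])cc1
F0 | step 2 | none | none
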